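## Retrosynthetic overview

1. Target ⇐ its C6 PMB ether. Ring D (oxepane) closes last, by the C3 tertiary hydroxyl displacing a C16 triflate; C15 comes from hydroboration of a C14 isopropenyl group; C11/C12 come from the silyl enol ether of a Diels–Alder adduct.
2. Rings B and C (tetrahydrofuran and cyclohexene) ⇐ one intramolecular Diels–Alder reaction of a 2-silyloxydiene (C10–C13) with an (E)-unsaturated Weinreb amide (C1=C14), both held on a 2,9-cis oxonene.
3. Ring A (oxonene) ⇐ Nozaki–Hiyama–Kishi closure of C6–C7 (aldehyde + (Z)-vinyl iodide); C6 is then set by oxidation and CBS reduction.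
4. Acyclic ether ⇐ key intermolecular Evans glycolate aldol (C2–C3) joining the N-glycolyl oxazolidinone that carries C7–C11 to acetaldehyde, then chelation-controlled Grignard addition to the derived methyl ketone (quaternary C3).
5. Glycolate ⇐ (R,Z)-iodoallylic alcohol from propane-1,3-diol (Noyori reduction of an ynone, hydroalumination/iodination). Ring order: A, then B + C together, then D.

Assumption: asbestinin-type numbering is used throughout (cyclohexane C1, C10–C14; ether bridge C2–O–C9; C3 bears C18; C7 bears C19; C12 bears C20; C14 bears C15 with C16 and C17), and the target is taken as drawn, (1S,2S,3S,6R,9S,10R,11R,12R,14S,15R) with a 7Z olefin.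

Abbreviations: TBS = tert-butyldimethylsilyl, TBDPS = tert-butyldiphenylsilyl, TES = triethylsilyl, TIPS = triisopropylsilyl, PMB = 4-methoxybenzyl.

## Route

Step 1
Reactants: 1 propane-1,3-diol
Product: 2 3-(TBS-oxy)propan-1-ol
Conditions: NaH (1.0 equiv), THF, 0 °C to rt; then TBSCl (1.0 equiv)
Reagents that add atoms: tert-butyldimethylsilyl chloride, CC(C)(C)[Si](C)(C)Cl
Why: Williamson-type monosilylation of the sparingly soluble monosodium salt of a symmetrical diol gives the mono-TBS ether selectively, and no stereocentre is formed.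

Step 2
Reactants: 2 3-(TBS-oxy)propan-1-ol
Product: 3 3-(TBS-oxy)propanal
Conditions: Dess–Martin periodinane, CH2Cl2, 0 °C to rt
Reagents that add atoms: none
Why: Dess–Martin oxidation of a primary alcohol stops cleanly at the aldehyde and leaves the silyl ether untouched.

Step 3
Reactants: 3 3-(TBS-oxy)propanal
Product: 4 rac-1-(TBS-oxy)hex-4-yn-3-ol
Conditions: CH3C≡CMgBr, THF, −78 to 0 °C; H2O quench
Reagents that add atoms: prop-1-ynylmagnesium bromide, CC#C[Mg]Br
Why: Grignard 1,2-addition installs C7, C8 and C19, and the racemic carbinol is of no consequence because C9 is reset in steps 4 and 5.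

Step 4
Reactants: 4 rac-1-(TBS-oxy)hex-4-yn-3-ol
Product: 5 1-(TBS-oxy)hex-4-yn-3-one
Conditions: Dess–Martin periodinane, CH2Cl2, rt
Reagents that add atoms: none
Why: Neutral Dess–Martin oxidation gives the ynone without β-elimination of the silyloxy group.

Step 5
Reactants: 5 1-(TBS-oxy)hex-4-yn-3-one
Product: 6 (R)-1-(TBS-oxy)hex-4-yn-3-ol
Conditions: Ru[(R,R)-TsDPEN](p-cymene) (1 mol%), i-PrOH, rt
Reagents that add atoms: none
Why: Noyori asymmetric transfer hydrogenation of an ynone, in which the alkynyl group takes the place normally held by an aryl group, so the (R,R)-catalyst gives the (R)-carbinol (C9) in high ee under base-free conditions.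

Step 6
Reactants: 6 (R)-1-(TBS-oxy)hex-4-yn-3-ol
Product: 8 (3R,4Z)-1-(TBS-oxy)-5-iodohex-4-en-3-ol, via cyclic alkenylaluminate 7 (not isolated)
Conditions: NaAlH2(OCH2CH2OMe)2, THF, 0 °C to rt; then I2, −78 to 0 °C
Reagents that add atoms: iodine, II; sodium bis(2-methoxyethoxy)aluminium dihydride, [Na+].[AlH2-](OCCOC)OCCOC (its aluminium and alkoxy groups sit in 7 only)
Why: Hydroxyl-directed trans-hydroalumination puts aluminium on the distal alkyne carbon cis to the carbinol carbon, and iodination with retention gives the (Z)-vinyl iodide (C7) without touching C9.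

Step 7
Reactants: 8 (3R,4Z)-iodoallylic alcohol; 9 bromoacetic acid
Product: 10 2-{[(3R,4Z)-1-(TBS-oxy)-5-iodohex-4-en-3-yl]oxy}acetic acid
Conditions: NaH (3 equiv), THF, 0 °C to rt; acidic work-up
Reagents that add atoms: none
Why: Williamson etherification of the sodium alkoxide with the bromoacetate dianion forms the future ring ether oxygen–C2 bond without affecting C9 or the vinyl iodide.

Step 8
Reactants: 10 glycolic acid ether; 11 (R)-4-benzyloxazolidin-2-one
Product: 13 (R)-4-benzyl-3-(2-{[(3R,4Z)-1-(TBS-oxy)-5-iodohex-4-en-3-yl]oxy}acetyl)oxazolidin-2-one, via mixed pivalic anhydride 12 (not isolated)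
Conditions: PivCl, Et3N, THF, −20 °C; then 11, LiCl, −20 °C to rt
Reagents that add atoms: pivaloyl chloride, CC(C)(C)C(=O)Cl (its acyl group sits in 12 only)
Why: N-acylation through the mixed anhydride occurs at the unhindered glycolyl carbonyl and installs the auxiliary without creating a stereocentre.

Step 9
Reactants: 13 N-glycolyl oxazolidinone; 14 acetaldehyde
Product: 17 (R)-4-benzyl-3-[(2R,3S)-2-{[(3R,4Z)-1-(TBS-oxy)-5-iodohex-4-en-3-yl]oxy}-3-hydroxybutanoyl]oxazolidin-2-one, via dibutylboron Z-enolate 15 (not isolated), via dibutylboron aldolate 16 (not isolated)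
Conditions: Bu2BOTf, Et3N, CH2Cl2, −78 to 0 °C; MeCHO, −78 to 0 °C; then pH 7 buffer, MeOH, H2O2
Reagents that add atoms: dibutylboron triflate, CCCCB(CCCC)OS(=O)(=O)C(F)(F)F (its boron sits in 15 and 16 only)
Why: Evans syn aldol in which the Z-boron enolate reacts through a Zimmerman–Traxler chair on the face away from the benzyl group, forming the C2–C3 bond and setting C2 in the target sense (the syn C3 carbinol is oxidised in step 12).

Step 10
Reactants: 17 syn aldol adduct
Product: 18 (2S,3S)-2-{[(3R,4Z)-1-(TBS-oxy)-5-iodohex-4-en-3-yl]oxy}butane-1,3-diol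
Conditions: LiBH4, MeOH (1 equiv), THF, 0 °C
Reagents that add atoms: none
Why: Reductive cleavage of the imide gives the C1 primary alcohol and returns the auxiliary, with no epimerisation at C2 and no reaction at the vinyl iodide.

Step 11
Reactants: 18 1,3-diol
Product: 19 (2S,3S)-4-(TBDPS-oxy)-3-{[(3R,4Z)-1-(TBS-oxy)-5-iodohex-4-en-3-yl]oxy}butan-2-ol
Conditions: TBDPSCl, imidazole, CH2Cl2, 0 °C
Reagents that add atoms: tert-butyldiphenylsilyl chloride, CC(C)(C)[Si](Cl)(c1ccccc1)c1ccccc1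
Why: The bulky silyl chloride reacts only at the primary C1 hydroxyl, giving a non-chelating protecting group for step 13.

Step 12
Reactants: 19 secondary alcohol
Product: 20 (S)-4-(TBDPS-oxy)-3-{[(3R,4Z)-1-(TBS-oxy)-5-iodohex-4-en-3-yl]oxy}butan-2-one
Conditions: Dess–Martin periodinane, pyridine, CH2Cl2, rt
Reagents that add atoms: none
Why: Buffered Dess–Martin oxidation gives the α-alkoxy methyl ketone (C3, C18) without epimerising C2 or eliminating the β-silyloxy group.

Step 13
Reactants: 20 methyl ketone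
Product: 21 (2S,3S)-1-(TBDPS-oxy)-2-{[(3R,4Z)-1-(TBS-oxy)-5-iodohex-4-en-3-yl]oxy}-3-methylhept-6-en-3-ol
Conditions: CH2=CHCH2CH2MgBr, THF, −78 °C
Reagents that add atoms: but-3-enylmagnesium bromide, C=CCC[Mg]Br
Why: Cram-chelate-controlled Grignard addition (magnesium bridging the ketone and the C2 ether oxygen, the silyl ether not competing) brings the C4–C6 chain in from the side of the C2 hydrogen and sets the quaternary C3 as 3S.

Step 14
Reactants: 21 tertiary alcohol
Product: 22 3-O-TES ether of 21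
Conditions: TESOTf, 2,6-lutidine, CH2Cl2, −78 to 0 °C
Reagents that add atoms: triethylsilyl triflate, CC[Si](CC)(CC)OS(=O)(=O)C(F)(F)F
Why: Silyl triflate silylation protects the hindered tertiary hydroxyl so that the γ-hydroxy aldehyde of the next step cannot close to a lactol.

Step 15
Reactants: 22 TES ether
Product: 23 (4S,5S)-6-(TBDPS-oxy)-5-{[(3R,4Z)-1-(TBS-oxy)-5-iodohex-4-en-3-yl]oxy}-4-methyl-4-(TES-oxy)hexanal
Conditions: OsO4 (2 mol%), NaIO4, 2,6-lutidine, dioxane/H2O (3:1), rt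
Reagents that add atoms: osmium tetroxide, O=[Os](=O)(=O)=O (transfers the new carbonyl oxygen and is regenerated by sodium periodate, [Na+].[O-]I(=O)(=O)=O)
Why: Lemieux–Johnson cleavage is selective for the monosubstituted terminal alkene over the hindered, electron-poor trisubstituted vinyl iodide and unveils the C6 aldehyde.

Step 16
Reactants: 23 iodo aldehyde
Product: 24 (2S,3S,7Z,9R)-2-(TBDPS-oxymethyl)-9-[2-(TBS-oxy)ethyl]-3,7-dimethyl-3-(TES-oxy)-2,3,4,5,6,9-hexahydrooxonin-6-ol (C6 epimers)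
Conditions: CrCl2 (10 equiv), NiCl2 (2 mol%), DMSO, rt, 0.005 M (slow addition)
Reagents that add atoms: none
Why: Nozaki–Hiyama–Kishi reaction, in which the vinyl iodide is activated by NiCl2/CrCl2 and adds only to the aldehyde, closes ring A at C6–C7 with retention of the Z-olefin, and the C6 epimer mixture is corrected in steps 17 and 18.

Step 17
Reactants: 24 oxonene alcohol
Product: 25 (2S,3S,7Z,9R)-oxonen-6-one (6-ketone of 24)
Conditions: Dess–Martin periodinane, pyridine, CH2Cl2, rt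
Reagents that add atoms: none
Why: Dess–Martin oxidation converges both C6 epimers on one Z-configured α-methyl enone.

Step 18
Reactants: 25 enone
Product: 26 (2S,3S,6R,7Z,9R)-oxonen-6-ol (single C6 epimer of 24)
Conditions: (S)-Me-CBS oxazaborolidine C18H20BNO (0.5 equiv), BH3·SMe2, THF, −40 °C; MeOH quench
Reagents that add atoms: none
Why: Corey–Bakshi–Shibata reduction, in which the α-methyl alkenyl group acts as the large substituent, so the (S)-catalyst delivers hydride 1,2 to give the 6R allylic alcohol under reagent control.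

Step 19
Reactants: 26 (6R)-allylic alcohol
Product: 27 6-O-PMB ether of 26
Conditions: NaH, 4-MeOC6H4CH2Cl, Bu4NI (cat.), DMF, 0 °C to rt
Reagents that add atoms: 4-methoxybenzyl chloride, COc1ccc(CCl)cc1
Why: Williamson etherification gives a C6 protecting group that survives acid, fluoride, Grignard, ylide and borane steps and is removed oxidatively at the end.

Step 20
Reactants: 27 PMB ether
Product: 28 diol with free C11 primary and C3 tertiary hydroxyls (TBDPS and PMB retained)
Conditions: camphor-10-sulfonic acid (0.2 equiv), MeOH/CH2Cl2 (1:1), 0 °C to rt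
Reagents that add atoms: none
Why: Acid methanolysis removes the primary TBS and the tertiary TES ethers far faster than the TBDPS ether, and the C3 protection is no longer needed once ring A exists.

Step 21
Reactants: 28 diol
Product: 29 C11 aldehyde
Conditions: Dess–Martin periodinane, pyridine, CH2Cl2, rt
Reagents that add atoms: none
Why: Only the primary alcohol can be oxidised, since the tertiary C3 hydroxyl is inert.

Step 22
Reactants: 29 C11 aldehyde
Product: 30 C11 isopropenyl carbinol (C11 epimers)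
Conditions: CH2=C(CH3)MgBr (2.5 equiv), THF, −78 °C
Reagents that add atoms: isopropenylmagnesium bromide, CC(=C)[Mg]Br
Why: Grignard addition installs C12, C13 and C20, and the C11 configuration is irrelevant because the carbinol is oxidised in step 24.

Step 23
Reactants: 30 isopropenyl carbinol
Product: 31 triol (C1, C3 and C11 hydroxyls free)
Conditions: Bu4NF, THF, 0 °C to rt
Reagents that add atoms: none
Why: Fluoride removes the TBDPS ether while no base-sensitive carbonyl group is present.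

Step 24
Reactants: 31 triol
Product: 32 keto aldehyde (C1 aldehyde, C11 isopropenyl ketone)
Conditions: Dess–Martin periodinane (3 equiv), pyridine, CH2Cl2, 0 °C to rt
Reagents that add atoms: none
Why: One Dess–Martin oxidation converts the primary C1 alcohol into the aldehyde and both C11 epimers into the same enone while the tertiary C3 hydroxyl is inert.

Step 25
Reactants: 32 keto aldehyde
Product: 33 (E)-unsaturated Weinreb amide (C1=C14) carrying the C11 isopropenyl ketone
Conditions: Ph3P=CHC(O)N(OMe)Me, CH2Cl2, rt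
Reagents that add atoms: N-methoxy-N-methyl-2-(triphenylphosphoranylidene)acetamide, CON(C)C(=O)C=P(c1ccccc1)(c1ccccc1)c1ccccc1
Why: The stabilised Wittig ylide reacts only with the aldehyde and gives the E-olefin, a dienophile that has no enolisable α-hydrogens to interfere in step 26.

Step 26
Reactants: 33 enone–enamide
Product: 35 tricyclic Diels–Alder adduct (rings A–C; C11 OTIPS enol ether with C11=C12; C14 C(O)N(OMe)Me; C1 C10 C14 configured as in the target), via silyl dienol ether tetraene 34 (not isolated)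
Conditions: TIPSOTf, Et3N, CH2Cl2, −78 to 0 °C; then toluene, 2,6-di-tert-butyl-4-methylphenol (cat.), 90 °C
Reagents that add atoms: triisopropylsilyl triflate, CC(C)[Si](OS(=O)(=O)C(F)(F)F)(C(C)C)C(C)C
Why: Soft enolisation can only occur toward C10 and gives the (Z)-2-silyloxydiene, which undergoes an intramolecular Diels–Alder reaction with the (E)-enamide through the tether-controlled exo mode enforced by the 2,9-cis oxonene, setting C1, C10 and C14 at once (H1/H10 cis and anti to H2/H9, C14 substituent trans to C2).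

Step 27
Reactants: 35 tricyclic Weinreb amide
Product: 36 C14 methyl ketone (C15 carbonyl, C17 methyl)
Conditions: MeMgBr (3 equiv), THF, 0 °C
Reagents that add atoms: methylmagnesium bromide, C[Mg]Br
Why: Weinreb ketone synthesis stops at the methyl ketone, the silyl enol ether is inert to the Grignard reagent, and the extra equivalent is consumed by the C3 hydroxyl.

Step 28
Reactants: 36 methyl ketone
Product: 37 C14 isopropenyl compound (C15=C16)
Conditions: Ph3PCH3Br, KOtBu, THF, 0 °C to rt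
Reagents that add atoms: methyltriphenylphosphonium bromide, C[P+](c1ccccc1)(c1ccccc1)c1ccccc1.[Br-]
Why: Wittig methylenation converts the only free ketone into the isopropenyl group while C11 is still masked as its silyl enol ether, and the equatorial C14 centre is the thermodynamically preferred one.

Step 29
Reactants: 37 silyl enol ether
Product: 38 C11 ketone with 12R methyl
Conditions: Bu4NF, AcOH, THF, −40 to 0 °C
Reagents that add atoms: none
Why: Fluoride desilylation with in-situ kinetic protonation by AcOH occurs on the convex face, anti to the pseudoaxial C9 substituent on C10, which places the C12 methyl on the concave face (12R).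

Step 30
Reactants: 38 ketone
Product: 39 11R alcohol (hydroxyl cis to the C12 methyl)
Conditions: NaBH4, MeOH, −20 °C
Reagents that add atoms: none
Why: Hydride attacks the C11 carbonyl from the convex face, away from the flanking C9 and C20 substituents, giving the 11R alcohol before the α-centre can epimerise.

Step 31
Reactants: 39 alcohol
Product: 40 C11 acetate
Conditions: Ac2O, pyridine, 4-(dimethylamino)pyridine (cat.), CH2Cl2, rt
Reagents that add atoms: acetic anhydride, CC(=O)OC(C)=O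
Why: Nucleophile-catalysed acylation esterifies the secondary C11 hydroxyl and leaves the hindered tertiary C3 hydroxyl free.

Step 32
Reactants: 40 acetate
Product: 42 C16 primary alcohol with 15R configuration, via B-alkyl-9-BBN adduct 41 (not isolated)
Conditions: 9-BBN, THF, 0 °C to rt; then H2O2, aq. NaHCO3, 0 °C to rt
Reagents that add atoms: hydrogen peroxide, OO; 9-borabicyclo[3.3.1]nonane, B1C2CCCC1CCC2 (its boron sits in 41 only)
Why: Anti-Markovnikov hydroboration with 9-BBN touches only the 1,1-disubstituted alkene and attacks its A(1,3)-minimised rotamer from the face of the C13 methylene, away from the ring-fusion carbon C1, which sets 15R, and the buffered oxidation spares the acetate.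

Step 33
Reactants: 42 hydroxy alcohol (C16 primary OH, C3 tertiary OH)
Product: 44 C6 PMB ether of the target (ring D closed), via primary triflate 43 (not isolated)
Conditions: Tf2O (1.1 equiv), 2,6-lutidine, CH2Cl2, −78 °C to rt
Reagents that add atoms: triflic anhydride, O=S(=O)(OS(=O)(=O)C(F)(F)F)C(F)(F)F (its triflyl group sits in 43 only)
Why: Selective triflation of the primary alcohol followed by intramolecular Williamson-type displacement by the C3 tertiary hydroxyl closes the seven-membered ether without touching any stereocentre.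

Step 34
Reactants: 44 PMB ether
Product: 45 target compound
Conditions: DDQ, CH2Cl2/pH 7 buffer (10:1), 0 °C
Reagents that add atoms: none
Why: Oxidative PMB cleavage under neutral conditions frees the C6 allylic alcohol and leaves the acetate, both ethers and the Z-olefin intact.

## Compound list

1 | propane-1,3-diol | OCCCO | starting material
2 | 3-(TBS-oxy)propan-1-ol | OCCCO[Si](C)(C)C(C)(C)C | intermediate
3 | 3-(TBS-oxy)propanal | O=CCCO[Si](C)(C)C(C)(C)C | intermediate
4 | rac-1-(TBS-oxy)hex-4-yn-3-ol | CC#CC(O)CCO[Si](C)(C)C(C)(C)C | intermediate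
5 | 1-(TBS-oxy)hex-4-yn-3-one | CC#CC(=O)CCO[Si](C)(C)C(C)(C)C | intermediate
6 | (R)-1-(TBS-oxy)hex-4-yn-3-ol | CC#C[C@H](O)CCO[Si](C)(C)C(C)(C)C | intermediate
7 | cyclic alkenylaluminate of 6, sodium salt (not isolated) | CC1=C[C@@H](CCO[Si](C)(C)C(C)(C)C)O[Al-]1(OCCOC)OCCOC.[Na+] | intermediate
8 | (3R,4Z)-1-(TBS-oxy)-5-iodohex-4-en-3-ol | C/C(I)=C/[C@H](O)CCO[Si](C)(C)C(C)(C)C | intermediate
9 | bromoacetic acid | OC(=O)CBr | starting material
10 | 2-{[(3R,4Z)-1-(TBS-oxy)-5-iodohex-4-en-3-yl]oxy}acetic acid | C/C(I)=C/[C@H](OCC(=O)O)CCO[Si](C)(C)C(C)(C)C | intermediate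
11 | (R)-4-benzyloxazolidin-2-one | O=C1N[C@H](Cc2ccccc2)CO1 | starting material
12 | mixed pivalic anhydride of 10 (not isolated) | C/C(I)=C/[C@H](OCC(=O)OC(=O)C(C)(C)C)CCO[Si](C)(C)C(C)(C)C | intermediate
13 | (R)-4-benzyl-3-(2-{[(3R,4Z)-1-(TBS-oxy)-5-iodohex-4-en-3-yl]oxy}acetyl)oxazolidin-2-one | C/C(I)=C/[C@H](OCC(=O)N1[C@H](Cc2ccccc2)COC1=O)CCO[Si](C)(C)C(C)(C)C | intermediate
14 | acetaldehyde | CC=O | starting material
15 | dibutylboron (Z)-enolate of 13 (not isolated) | CCCCB(CCCC)O/C(=C\O[C@H](CCO[Si](C)(C)C(C)(C)C)/C=C(/C)I)N1[C@H](Cc2ccccc2)COC1=O | intermediate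
16 | dibutylboron aldolate of 17 (not isolated) | C[C@H](OB(CCCC)CCCC)[C@@H](O[C@H](CCO[Si](C)(C)C(C)(C)C)/C=C(/C)I)C(=O)N1[C@H](Cc2ccccc2)COC1=O | intermediate
17 | (R)-4-benzyl-3-[(2R,3S)-2-{[(3R,4Z)-1-(TBS-oxy)-5-iodohex-4-en-3-yl]oxy}-3-hydroxybutanoyl]oxazolidin-2-one | C[C@H](O)[C@@H](O[C@H](CCO[Si](C)(C)C(C)(C)C)/C=C(/C)I)C(=O)N1[C@H](Cc2ccccc2)COC1=O | intermediate
18 | (2S,3S)-2-{[(3R,4Z)-1-(TBS-oxy)-5-iodohex-4-en-3-yl]oxy}butane-1,3-diol | C[C@H](O)[C@H](CO)O[C@H](CCO[Si](C)(C)C(C)(C)C)/C=C(/C)I | intermediate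
19 | (2S,3S)-4-(TBDPS-oxy)-3-{[(3R,4Z)-1-(TBS-oxy)-5-iodohex-4-en-3-yl]oxy}butan-2-ol | C[C@H](O)[C@H](CO[Si](c1ccccc1)(c1ccccc1)C(C)(C)C)O[C@H](CCO[Si](C)(C)C(C)(C)C)/C=C(/C)I | intermediate
20 | (S)-4-(TBDPS-oxy)-3-{[(3R,4Z)-1-(TBS-oxy)-5-iodohex-4-en-3-yl]oxy}butan-2-one | CC(=O)[C@H](CO[Si](c1ccccc1)(c1ccccc1)C(C)(C)C)O[C@H](CCO[Si](C)(C)C(C)(C)C)/C=C(/C)I | intermediate
21 | (2S,3S)-1-(TBDPS-oxy)-2-{[(3R,4Z)-1-(TBS-oxy)-5-iodohex-4-en-3-yl]oxy}-3-methylhept-6-en-3-ol | C=CCC[C@](C)(O)[C@H](CO[Si](c1ccccc1)(c1ccccc1)C(C)(C)C)O[C@H](CCO[Si](C)(C)C(C)(C)C)/C=C(/C)I | intermediate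
22 | 3-O-TES ether of 21 | C=CCC[C@](C)(O[Si](CC)(CC)CC)[C@H](CO[Si](c1ccccc1)(c1ccccc1)C(C)(C)C)O[C@H](CCO[Si](C)(C)C(C)(C)C)/C=C(/C)I | intermediate
23 | (4S,5S)-6-(TBDPS-oxy)-5-{[(3R,4Z)-1-(TBS-oxy)-5-iodohex-4-en-3-yl]oxy}-4-methyl-4-(TES-oxy)hexanal | O=CCC[C@](C)(O[Si](CC)(CC)CC)[C@H](CO[Si](c1ccccc1)(c1ccccc1)C(C)(C)C)O[C@H](CCO[Si](C)(C)C(C)(C)C)/C=C(/C)I | intermediate
24 | (2S,3S,7Z,9R)-2-(TBDPS-oxymethyl)-9-[2-(TBS-oxy)ethyl]-3,7-dimethyl-3-(TES-oxy)-2,3,4,5,6,9-hexahydrooxonin-6-ol, C6 epimers | CC(C)(C)[Si](c1ccccc1)(c1ccccc1)OC[C@@H]1O[C@H](CCO[Si](C)(C)C(C)(C)C)/C=C(/C)C(O)CC[C@]1(C)O[Si](CC)(CC)CC | intermediate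
25 | (2S,3S,7Z,9R)-oxonen-6-one, 6-ketone of 24 | CC(C)(C)[Si](c1ccccc1)(c1ccccc1)OC[C@@H]1O[C@H](CCO[Si](C)(C)C(C)(C)C)/C=C(/C)C(=O)CC[C@]1(C)O[Si](CC)(CC)CC | intermediate
26 | (2S,3S,6R,7Z,9R)-oxonen-6-ol, single epimer of 24 | CC(C)(C)[Si](c1ccccc1)(c1ccccc1)OC[C@@H]1O[C@H](CCO[Si](C)(C)C(C)(C)C)/C=C(/C)[C@H](O)CC[C@]1(C)O[Si](CC)(CC)CC | intermediate
27 | 6-O-PMB ether of 26 | CC(C)(C)[Si](c1ccccc1)(c1ccccc1)OC[C@@H]1O[C@H](CCO[Si](C)(C)C(C)(C)C)/C=C(/C)[C@H](OCc2ccc(OC)cc2)CC[C@]1(C)O[Si](CC)(CC)CC | intermediate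
28 | (2S,3S,6R,7Z,9R)-oxonene with C1 OTBDPS, C6 OPMB, free C3 OH and free C11 primary OH | CC(C)(C)[Si](c1ccccc1)(c1ccccc1)OC[C@@H]1O[C@H](CCO)/C=C(/C)[C@H](OCc2ccc(OC)cc2)CC[C@]1(C)O | intermediate
29 | C11 aldehyde of 28 | CC(C)(C)[Si](c1ccccc1)(c1ccccc1)OC[C@@H]1O[C@H](CC=O)/C=C(/C)[C@H](OCc2ccc(OC)cc2)CC[C@]1(C)O | intermediate
30 | C11 isopropenyl carbinol, C11 epimers | CC(C)(C)[Si](c1ccccc1)(c1ccccc1)OC[C@@H]1O[C@H](CC(O)C(C)=C)/C=C(/C)[C@H](OCc2ccc(OC)cc2)CC[C@]1(C)O | intermediate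
31 | triol: 30 without the TBDPS group | OC[C@@H]1O[C@H](CC(O)C(C)=C)/C=C(/C)[C@H](OCc2ccc(OC)cc2)CC[C@]1(C)O | intermediate
32 | keto aldehyde: C1 aldehyde and C11 isopropenyl ketone, configuration as in 31 | O=C[C@@H]1O[C@H](CC(=O)C(C)=C)/C=C(/C)[C@H](OCc2ccc(OC)cc2)CC[C@]1(C)O | intermediate
33 | (E)-unsaturated Weinreb amide (C1=C14) with C11 isopropenyl ketone | CON(C)C(=O)/C=C/[C@@H]1O[C@H](CC(=O)C(C)=C)/C=C(/C)[C@H](OCc2ccc(OC)cc2)CC[C@]1(C)O | intermediate
34 | (Z)-TIPS dienol ether tetraene (not isolated) | CON(C)C(=O)/C=C/[C@@H]1O[C@H](/C=C(O[Si](C(C)C)(C(C)C)C(C)C)/C(C)=C)/C=C(/C)[C@H](OCc2ccc(OC)cc2)CC[C@]1(C)O | intermediate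
35 | tricyclic Diels–Alder adduct: C11 OTIPS enol ether, C14 Weinreb amide, C3 OH, C6 OPMB; C1, C2, C3, C6, C9, C10, C14 arranged as in the target | CON(C)C(=O)[C@@H]1CC(C)=C(O[Si](C(C)C)(C(C)C)C(C)C)[C@@H]2[C@H]1[C@@H]3O[C@H]2/C=C(/C)[C@H](OCc4ccc(OC)cc4)CC[C@]3(C)O | intermediate
36 | C14 methyl ketone of the tricycle | CC(=O)[C@@H]1CC(C)=C(O[Si](C(C)C)(C(C)C)C(C)C)[C@@H]2[C@H]1[C@@H]3O[C@H]2/C=C(/C)[C@H](OCc4ccc(OC)cc4)CC[C@]3(C)O | intermediate
37 | C14 isopropenyl tricycle, C11 OTIPS enol ether | C=C(C)[C@@H]1CC(C)=C(O[Si](C(C)C)(C(C)C)C(C)C)[C@@H]2[C@H]1[C@@H]3O[C@H]2/C=C(/C)[C@H](OCc4ccc(OC)cc4)CC[C@]3(C)O | intermediate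
38 | C11 ketone with 12R methyl | C=C(C)[C@@H]1C[C@@H](C)C(=O)[C@@H]2[C@H]1[C@@H]3O[C@H]2/C=C(/C)[C@H](OCc4ccc(OC)cc4)CC[C@]3(C)O | intermediate
39 | 11R alcohol, 12R methyl | C=C(C)[C@@H]1C[C@@H](C)[C@@H](O)[C@@H]2[C@H]1[C@@H]3O[C@H]2/C=C(/C)[C@H](OCc4ccc(OC)cc4)CC[C@]3(C)O | intermediate
40 | C11 acetate of 39 | C=C(C)[C@@H]1C[C@@H](C)[C@@H](OC(C)=O)[C@@H]2[C@H]1[C@@H]3O[C@H]2/C=C(/C)[C@H](OCc4ccc(OC)cc4)CC[C@]3(C)O | intermediate
41 | B-alkyl-9-BBN adduct at C16 (not isolated) | B1(C2CCCC1CCC2)C[C@H](C)[C@@H]3C[C@@H](C)[C@@H](OC(C)=O)[C@@H]4[C@H]3[C@@H]5O[C@H]4/C=C(/C)[C@H](OCc6ccc(OC)cc6)CC[C@]5(C)O | intermediate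
42 | C16 primary alcohol, 15R, with free C3 OH | OC[C@H](C)[C@@H]1C[C@@H](C)[C@@H](OC(C)=O)[C@@H]2[C@H]1[C@@H]3O[C@H]2/C=C(/C)[C@H](OCc4ccc(OC)cc4)CC[C@]3(C)O | intermediate
43 | C16 primary triflate of 42 (not isolated) | O=S(=O)(OC[C@H](C)[C@@H]1C[C@@H](C)[C@@H](OC(C)=O)[C@@H]2[C@H]1[C@@H]3O[C@H]2/C=C(/C)[C@H](OCc4ccc(OC)cc4)CC[C@]3(C)O)C(F)(F)F | intermediate
44 | 6-O-PMB ether of the target (tetracycle) | CC(=O)O[C@H]1[C@@H]2[C@@H]3[C@@H](C[C@H]1C)[C@@H](C)CO[C@@]1(C)CC[C@@H](OCc4ccc(OC)cc4)/C(C)=C\[C@@H]2O[C@@H]31 | intermediate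
45 | target, (1S,2S,3S,6R,9S,10R,11R,12R,14S,15R,7Z) | CC(=O)O[C@H]1[C@@H]2[C@@H]3[C@@H](C[C@H]1C)[C@@H](C)CO[C@@]1(C)CC[C@@H](O)/C(C)=C\[C@@H]2O[C@@H]31 | target

## Step count and risks

Total steps: 34. Longest linear sequence: 34 steps (fully linear from propane-1,3-diol).

The three steps most likely to fail:

Step 16 (nine-membered ring closure). The risk is oligomerisation or simple loss of iodine instead of cyclisation. The fallback sets out from aldehyde 23. Pinnick oxidation (NaClO2, NaH2PO4, 2-methylbut-2-ene, t-BuOH/H2O) gives the carboxylic acid F1. Coupling with MeNHOMe·HCl (EDC·HCl, 4-(dimethylamino)pyridine, CH2Cl2) gives the Weinreb amide F2. Slow addition of F2 to t-BuLi (2.2 equiv, THF, −78 °C, 0.005 M) triggers iodine–lithium exchange and intramolecular acylation, which delivers enone 25 directly. The route is rejoined at 25 and step 17 is skipped.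

Step 26 (silyl dienol ether formation and intramolecular Diels–Alder). The risk is that the unsaturated Weinreb amide is too weak a dienophile and the silyloxydiene degrades on heating. The fallback sets out from keto aldehyde 32. Wittig reaction with Ph3P=CHCHO (toluene, rt) gives the (E)-enal F3. TIPSOTf/Et3N (CH2Cl2, −78 to 0 °C) gives the silyl dienol ether F4, whose much more electron-poor enal cyclises at or below room temperature in the same tether-controlled exo mode to the tricyclic aldehyde F5. MeMgBr (THF, −78 °C) gives the secondary alcohol F6 (carbinol epimers), and Dess–Martin oxidation returns the route at methyl ketone 36.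

Step 29 (C12 by kinetic protonation). The risk is that the two C12 epimers of the ketone are close in energy, so poor facial selectivity or equilibration gives mixtures. The fallback sets out from silyl enol ether 37. NBS (THF, −78 °C) gives the α-bromo ketone F7 (either C12 epimer). Bu3SnH with Et3B/air (toluene, −78 °C) reduces F7 through the planar C12 radical, the bulky stannane delivering hydrogen from the convex face under non-basic, non-equilibrating conditions. The route is rejoined at ketone 38.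

## Further compounds

F1 | step 16 | (4S,5S)-6-(TBDPS-oxy)-5-{[(3R,4Z)-1-(TBS-oxy)-5-iodohex-4-en-3-yl]oxy}-4-methyl-4-(TES-oxy)hexanoic acid | OC(=O)CC[C@](C)(O[Si](CC)(CC)CC)[C@H](CO[Si](c1ccccc1)(c1ccccc1)C(C)(C)C)O[C@H](CCO[Si](C)(C)C(C)(C)C)/C=C(/C)I
F2 | step 16 | N-methoxy-N-methyl amide of F1 | CON(C)C(=O)CC[C@](C)(O[Si](CC)(CC)CC)[C@H](CO[Si](c1ccccc1)(c1ccccc1)C(C)(C)C)O[C@H](CCO[Si](C)(C)C(C)(C)C)/C=C(/C)I
F3 | step 26 | (E)-enal (C1=C14, C15 aldehyde) with C11 isopropenyl ketone | O=C/C=C/[C@@H]1O[C@H](CC(=O)C(C)=C)/C=C(/C)[C@H](OCc2ccc(OC)cc2)CC[C@]1(C)O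
F4 | step 26 | (Z)-TIPS dienol ether of F3 | O=C/C=C/[C@@H]1O[C@H](/C=C(O[Si](C(C)C)(C(C)C)C(C)C)/C(C)=C)/C=C(/C)[C@H](OCc2ccc(OC)cc2)CC[C@]1(C)O
F5 | step 26 | tricyclic C14 aldehyde (analogue of 35) | O=C[C@@H]1CC(C)=C(O[Si](C(C)C)(C(C)C)C(C)C)[C@@H]2[C@H]1[C@@H]3O[C@H]2/C=C(/C)[C@H](OCc4ccc(OC)cc4)CC[C@]3(C)O
F6 | step 26 | tricyclic C15 secondary alcohol, carbinol epimers | CC(O)[C@@H]1CC(C)=C(O[Si](C(C)C)(C(C)C)C(C)C)[C@@H]2[C@H]1[C@@H]3O[C@H]2/C=C(/C)[C@H](OCc4ccc(OC)cc4)CC[C@]3(C)O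
F7 | step 29 | 12-bromo C11 ketone, C12 epimers | C=C(C)[C@@H]1CC(C)(Br)C(=O)[C@@H]2[C@H]1[C@@H]3O[C@H]2/C=C(/C)[C@H](OCc4ccc(OC)cc4)CC[C@]3(C)O
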